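**Retrosynthetic overview**
1. Target 27 ⇒ primary-selective O-acetylation of threo-diol 26 ⇒ reductive removal of the auxiliary from syn-aldol adduct 25.
2. 25 ⇒ late Evans boron aldol (C7–C8 bond, sets both stereocentres) between aryloxyacetyl imide 22 and 3,4,5-trimethoxybenzaldehyde 6.
3. 22 ⇒ SN2 O-alkylation of 4-allyl-2,6-dimethoxyphenol 16 with bromoacetyl imide 21, itself made from L-valinol and bromoacetyl bromide.
4. 16 ⇒ para-Claisen of allyl syringyl ether ⇐ resorcinol (methylation, then ortho-lithiation/borylation/oxidation). 6 ⇐ p-cresol (ring bromination, side-chain oxidation, Cu methoxylation, methylation).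
5. Rings: both arenes are bought intact. The only ring built is the oxazolidinone auxiliary (step 9), which is cut off again in step 13.

Assumption: the SMILES is read as the (7R,8R)-threo isomer, which is (2R,3R) in propyl acetate numbering. Commodity reagents that deliver only heteroatoms, methyl, acetyl or the carbamate C=O are treated as reagents and are not numbered.

**Branch A: aldehyde 6**

Step 1
Reactants: 1 p-cresol (4-methylphenol)
Product: 2 2,6-dibromo-4-methylphenol
Conditions: Br2 (2.05 equiv), CH2Cl2/AcOH, 0 °C → rt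
Reagents that add atoms: bromine BrBr
Why: Electrophilic aromatic bromination, in which the OH group directs to its two free ortho positions because the para position carries the methyl group.

Step 2
Reactants: 2 2,6-dibromo-4-methylphenol
Product: 4 3,5-dibromo-4-hydroxybenzaldehyde, via benzal bromide 3 (not isolated)
Conditions: Br2 (2.1 equiv), o-dichlorobenzene, 150–160 °C; then H2O, 100 °C
Reagents that add atoms: water O (aldehyde oxygen); bromine BrBr (its atoms stay only in 3)
Why: With the activated ring positions blocked, hot bromine performs a benzylic (side-chain) dibromination, and hydrolysis of the p-hydroxy-activated gem-dibromide gives the aldehyde.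

Step 3
Reactants: 4 3,5-dibromo-4-hydroxybenzaldehyde
Product: 5 syringaldehyde (4-hydroxy-3,5-dimethoxybenzaldehyde)
Conditions: NaOMe (4 equiv), CuCl (10 mol %), DMF/MeOH, 110 °C; acidic work-up
Reagents that add atoms: sodium methoxide [Na+].[O-]C
Why: Copper(I)-catalysed Ullmann-type methoxylation replaces both aryl bromides, while the phenoxide formed in situ protects the aldehyde from attack by methoxide.

Step 4
Reactants: 5 syringaldehyde
Product: 6 3,4,5-trimethoxybenzaldehyde
Conditions: MeI (1.3 equiv), K2CO3, DMF, rt → 40 °C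
Reagents that add atoms: methyl iodide CI
Why: Williamson O-methylation of the only acidic OH group, with no other nucleophilic site present.

**Branch B: phenol 16**

Step 5
Reactants: 7 resorcinol
Product: 8 1,3-dimethoxybenzene
Conditions: Me2SO4 (2.3 equiv), K2CO3, acetone, reflux
Reagents that add atoms: dimethyl sulfate COS(=O)(=O)OC
Why: Double Williamson O-methylation, in which the hard electrophile with carbonate in acetone favours O- over C-alkylation.

Step 6
Reactants: 8 1,3-dimethoxybenzene
Product: 11 2,6-dimethoxyphenol (syringol), via aryllithium 9 (not isolated), via dimethyl arylboronate 10 (not isolated)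
Conditions: n-BuLi (1.1 equiv), THF, 0 °C → rt; B(OMe)3, −78 °C → rt; AcOH, 30 % H2O2, 0 °C → rt
Reagents that add atoms: hydrogen peroxide OO (phenol oxygen); n-butyllithium [Li]CCCC (Li only in 9); trimethyl borate COB(OC)OC (boron unit only in 10)
Why: Directed ortho-metalation occurs only at C2 between the two OMe groups, and borylation followed by peroxide oxidation (1,2-aryl shift from B to O) turns C–Li into C–OH.

Step 7
Reactants: 11 2,6-dimethoxyphenol; 12 allyl bromide
Product: 13 2-(allyloxy)-1,3-dimethoxybenzene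
Conditions: K2CO3, acetone, reflux
Reagents that add atoms: none
Why: Williamson ether synthesis with a reactive allylic halide, and C-allylation is suppressed because both ortho positions are substituted.

Step 8
Reactants: 13 2-(allyloxy)-1,3-dimethoxybenzene
Product: 16 4-allyl-2,6-dimethoxyphenol, via ortho-dienone 14 (not isolated), via para-dienone 15 (not isolated)
Conditions: N,N-diethylaniline, 200–210 °C, Ar, 4–6 h
Reagents that add atoms: none
Why: In this para-Claisen rearrangement the first [3,3] shift gives an ortho-dienone that cannot enolise, so a Cope [3,3] shift carries the allyl group to C4 and tautomerisation restores the phenol.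

**Branch C: chiral C2 unit 21**

Step 9
Reactants: 17 L-valinol, (S)-2-amino-3-methylbutan-1-ol
Product: 18 (S)-4-isopropyloxazolidin-2-one
Conditions: (EtO)2CO, K2CO3 (cat.), 130 °C, EtOH distilled off
Reagents that add atoms: diethyl carbonate CCOC(=O)OCC
Why: Cyclocarbonylation (N-acylation, then intramolecular transesterification) is driven by removal of ethanol, and the stereocentre comes unchanged from L-valinol.

Step 10
Reactants: 18 (S)-4-isopropyloxazolidin-2-one; 19 bromoacetyl bromide
Product: 21 (S)-3-(2-bromoacetyl)-4-isopropyloxazolidin-2-one, via N-lithio oxazolidinone 20 (not isolated)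
Conditions: n-BuLi (1.0 equiv), THF, −78 °C; then 19, −78 → 0 °C
Reagents that add atoms: n-butyllithium [Li]CCCC (Li only in 20)
Why: In this N-acylation of the lithiated carbamate, the acyl bromide reacts far faster than the alkyl bromide at −78 °C, so the C–Br bond survives.

**Union and endgame**

Step 11
Reactants: 16 4-allyl-2,6-dimethoxyphenol; 21 (S)-3-(2-bromoacetyl)-4-isopropyloxazolidin-2-one
Product: 22 (S)-3-[2-(4-allyl-2,6-dimethoxyphenoxy)acetyl]-4-isopropyloxazolidin-2-one
Conditions: anhydrous K2CO3 (1.5 equiv), acetone, rt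
Reagents that add atoms: none
Why: SN2 (Williamson) displacement at a carbonyl-activated primary bromide proceeds readily, whereas attack of the phenoxide at the imide C=O is unproductive because phenoxide is the better leaving group and is expelled again.

Step 12
Reactants: 22 (S)-3-[2-(4-allyl-2,6-dimethoxyphenoxy)acetyl]-4-isopropyloxazolidin-2-one; 6 3,4,5-trimethoxybenzaldehyde
Product: 25 (S)-3-[(2S,3R)-2-(4-allyl-2,6-dimethoxyphenoxy)-3-hydroxy-3-(3,4,5-trimethoxyphenyl)propanoyl]-4-isopropyloxazolidin-2-one, via Z-boron enolate 23 (not isolated), via boron aldolate 24 (not isolated)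
Conditions: Bu2BOTf (1.2 equiv), Et3N (1.4 equiv), CH2Cl2, −78 → 0 °C; 6, −78 → 0 °C; pH 7 buffer, MeOH, 30 % H2O2, 0 °C
Reagents that add atoms: di-n-butylboron triflate CCCCB(CCCC)OS(=O)(=O)C(F)(F)F (Bu2B unit only in 23 and 24)
Why: In this Evans syn-aldol the Z-boron enolate reacts through a Zimmerman–Traxler chair in which the dipole-opposed (S)-isopropyl auxiliary shields one face, which sets C8 and C7 together as the syn (2S,3R) adduct, i.e. the threo relationship of the target.

Step 13
Reactants: 25 syn-aldol imide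
Product: 26 (1R,2R)-2-(4-allyl-2,6-dimethoxyphenoxy)-1-(3,4,5-trimethoxyphenyl)propane-1,3-diol
Conditions: LiBH4 (2.5 equiv), MeOH (2.5 equiv), THF, 0 °C
Reagents that add atoms: none
Why: Reductive auxiliary cleavage with LiBH4 reduces only the exocyclic imide carbonyl to CH2OH and touches neither stereocentre nor the allyl group, so C8 changes only its descriptor from S to R through the change in CIP priorities.

Step 14
Reactants: 26 (1R,2R)-diol
Product: 27 (2R,3R)-2-(4-allyl-2,6-dimethoxyphenoxy)-3-hydroxy-3-(3,4,5-trimethoxyphenyl)propyl acetate (target)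
Conditions: AcCl (1.05 equiv), 2,4,6-collidine (2 equiv), CH2Cl2, −78 °C
Reagents that add atoms: acetyl chloride CC(=O)Cl
Why: In this kinetically controlled chemoselective acylation the unhindered primary OH reacts much faster than the secondary benzylic OH next to the bulky aryloxy group, and no stereocentre is involved.

**Compound list**
1 | p-cresol | Cc1ccc(O)cc1 | starting material
2 | 2,6-dibromo-4-methylphenol | Cc1cc(Br)c(O)c(Br)c1 | intermediate
3 | 2,6-dibromo-4-(dibromomethyl)phenol (benzal bromide) | BrC(Br)c1cc(Br)c(O)c(Br)c1 | intermediate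
4 | 3,5-dibromo-4-hydroxybenzaldehyde | O=Cc1cc(Br)c(O)c(Br)c1 | intermediate
5 | syringaldehyde | COc1cc(C=O)cc(OC)c1O | intermediate
6 | 3,4,5-trimethoxybenzaldehyde | COc1cc(C=O)cc(OC)c1OC | intermediate
7 | resorcinol | Oc1cccc(O)c1 | starting material
8 | 1,3-dimethoxybenzene | COc1cccc(OC)c1 | intermediate
9 | 2,6-dimethoxyphenyllithium | [Li]c1c(OC)cccc1OC | intermediate
10 | dimethyl (2,6-dimethoxyphenyl)boronate | COB(OC)c1c(OC)cccc1OC | intermediate
11 | 2,6-dimethoxyphenol | COc1cccc(OC)c1O | intermediate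
12 | allyl bromide | C=CCBr | starting material
13 | 2-(allyloxy)-1,3-dimethoxybenzene | C=CCOc1c(OC)cccc1OC | intermediate
14 | 6-allyl-2,6-dimethoxycyclohexa-2,4-dien-1-one (racemic) | C=CCC1(OC)C=CC=C(OC)C1=O | intermediate
15 | 4-allyl-2,6-dimethoxycyclohexa-2,5-dien-1-one | C=CCC1C=C(OC)C(=O)C(OC)=C1 | intermediate
16 | 4-allyl-2,6-dimethoxyphenol | C=CCc1cc(OC)c(O)c(OC)c1 | intermediate
17 | L-valinol, (S)-2-amino-3-methylbutan-1-ol | CC(C)[C@H](N)CO | starting material
18 | (S)-4-isopropyloxazolidin-2-one | CC(C)[C@H]1COC(=O)N1 | intermediate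
19 | bromoacetyl bromide | BrCC(=O)Br | starting material
20 | lithium salt of (S)-4-isopropyloxazolidin-2-one | CC(C)[C@H]1COC(=O)N1[Li] | intermediate
21 | (S)-3-(2-bromoacetyl)-4-isopropyloxazolidin-2-one | CC(C)[C@H]1COC(=O)N1C(=O)CBr | intermediate
22 | (S)-3-[2-(4-allyl-2,6-dimethoxyphenoxy)acetyl]-4-isopropyloxazolidin-2-one | CC(C)[C@H]1COC(=O)N1C(=O)COc1c(OC)cc(CC=C)cc1OC | intermediate
23 | (Z)-dibutylboron enolate of 22 | CC(C)[C@H]1COC(=O)N1/C(OB(CCCC)CCCC)=C/Oc1c(OC)cc(CC=C)cc1OC | intermediate
24 | dibutylboron aldolate of 25, (2S,3R) | CC(C)[C@H]1COC(=O)N1C(=O)[C@@H](Oc1c(OC)cc(CC=C)cc1OC)[C@H](OB(CCCC)CCCC)c1cc(OC)c(OC)c(OC)c1 | intermediate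
25 | (S)-3-[(2S,3R)-2-(4-allyl-2,6-dimethoxyphenoxy)-3-hydroxy-3-(3,4,5-trimethoxyphenyl)propanoyl]-4-isopropyloxazolidin-2-one | CC(C)[C@H]1COC(=O)N1C(=O)[C@@H](Oc1c(OC)cc(CC=C)cc1OC)[C@H](O)c1cc(OC)c(OC)c(OC)c1 | intermediate
26 | (1R,2R)-2-(4-allyl-2,6-dimethoxyphenoxy)-1-(3,4,5-trimethoxyphenyl)propane-1,3-diol | C=CCc1cc(OC)c(O[C@H](CO)[C@H](O)c2cc(OC)c(OC)c(OC)c2)c(OC)c1 | intermediate
27 | (2R,3R)-2-(4-allyl-2,6-dimethoxyphenoxy)-3-hydroxy-3-(3,4,5-trimethoxyphenyl)propyl acetate | C=CCc1cc(OC)c(O[C@H](COC(C)=O)[C@H](O)c2cc(OC)c(OC)c(OC)c2)c(OC)c1 | target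

**Step count**
- Total step count: 14.
- Longest linear sequence: 8 steps (5, 6, 7, 8, 11, 12, 13, 14, starting from resorcinol).
- The p-cresol line runs 7 steps to the target and the valinol line runs 6.

**Three steps most likely to fail**

Step 11 (hindered phenoxide on a base-sensitive α-bromo imide; imide cleavage or self-condensation of 21 could compete). The fallback sets out from 16 and comes back at 22. Phenol 16 is alkylated with ethyl bromoacetate and K2CO3 in acetone to give ethyl 2-(4-allyl-2,6-dimethoxyphenoxy)acetate F1. This is saponified with LiOH in THF/H2O to 2-(4-allyl-2,6-dimethoxyphenoxy)acetic acid F2. The acid is activated with pivaloyl chloride and Et3N at −20 °C as the mixed 2-(4-allyl-2,6-dimethoxyphenoxy)acetic pivalic anhydride F3. Lithiated auxiliary 20, made from 18, attacks F3 at the less hindered carbonyl to give 22. The ether bond is thus made on a robust ester and the imide is formed last.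

Step 12 (the bulky, chelating 2,6-dimethoxyphenoxy group may slow enolisation or erode the dr, and the electron-rich aldehyde is sluggish and prone to retro-aldol). The fallback sets out from 16 and 6 and comes back at 26. It replaces auxiliary control with catalytic dynamic kinetic resolution.
- Phenol 16 with methyl bromoacetate and K2CO3 gives methyl 2-(4-allyl-2,6-dimethoxyphenoxy)acetate F4.
- The LDA enolate of F4 adds to 6 at −78 °C to give methyl 2-(4-allyl-2,6-dimethoxyphenoxy)-3-hydroxy-3-(3,4,5-trimethoxyphenyl)propanoate as a racemic diastereomer mixture F5.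
- Dess–Martin oxidation gives the configurationally labile methyl 2-(4-allyl-2,6-dimethoxyphenoxy)-3-oxo-3-(3,4,5-trimethoxyphenyl)propanoate F6.
- Noyori transfer hydrogenation with RuCl[(S,S)-TsDPEN](p-cymene) in HCO2H/Et3N follows. It is syn-selective for α-alkoxy β-keto esters and gives the (R)-carbinol by the aryl-ketone model. The product is methyl (2S,3R)-2-(4-allyl-2,6-dimethoxyphenoxy)-3-hydroxy-3-(3,4,5-trimethoxyphenyl)propanoate F7.
- LiBH4 reduction of F7 gives 26.

Step 14 (over-acetylation or 1,3-acetyl migration). The fallback sets out from 25 and comes back at 27. It differentiates the two hydroxyl groups before the primary one exists.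
- Adduct 25 is silylated with TBSOTf and 2,6-lutidine to give the O-TBS ether of the aldol imide F8.
- LiBH4 removes the auxiliary to give (2R,3R)-2-(4-allyl-2,6-dimethoxyphenoxy)-3-(tert-butyldimethylsilyloxy)-3-(3,4,5-trimethoxyphenyl)propan-1-ol F9.
- Ac2O, pyridine and DMAP acetylate the only free OH to give the corresponding O-TBS propyl acetate F10.
- HF·pyridine in THF at 0 °C, a non-basic medium in which the acetyl group does not migrate, gives 27.

**Further compounds**
F1 | step 11 | ethyl 2-(4-allyl-2,6-dimethoxyphenoxy)acetate | CCOC(=O)COc1c(OC)cc(CC=C)cc1OC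
F2 | step 11 | 2-(4-allyl-2,6-dimethoxyphenoxy)acetic acid | OC(=O)COc1c(OC)cc(CC=C)cc1OC
F3 | step 11 | 2-(4-allyl-2,6-dimethoxyphenoxy)acetic pivalic anhydride | CC(C)(C)C(=O)OC(=O)COc1c(OC)cc(CC=C)cc1OC
F4 | step 12 | methyl 2-(4-allyl-2,6-dimethoxyphenoxy)acetate | COC(=O)COc1c(OC)cc(CC=C)cc1OC
F5 | step 12 | methyl 2-(4-allyl-2,6-dimethoxyphenoxy)-3-hydroxy-3-(3,4,5-trimethoxyphenyl)propanoate (racemic diastereomer mixture) | COC(=O)C(Oc1c(OC)cc(CC=C)cc1OC)C(O)c1cc(OC)c(OC)c(OC)c1
F6 | step 12 | methyl 2-(4-allyl-2,6-dimethoxyphenoxy)-3-oxo-3-(3,4,5-trimethoxyphenyl)propanoate (racemic, labile) | COC(=O)C(Oc1c(OC)cc(CC=C)cc1OC)C(=O)c1cc(OC)c(OC)c(OC)c1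
F7 | step 12 | methyl (2S,3R)-2-(4-allyl-2,6-dimethoxyphenoxy)-3-hydroxy-3-(3,4,5-trimethoxyphenyl)propanoate | COC(=O)[C@@H](Oc1c(OC)cc(CC=C)cc1OC)[C@H](O)c1cc(OC)c(OC)c(OC)c1
F8 | step 14 | (S)-3-[(2S,3R)-2-(4-allyl-2,6-dimethoxyphenoxy)-3-(tert-butyldimethylsilyloxy)-3-(3,4,5-trimethoxyphenyl)propanoyl]-4-isopropyloxazolidin-2-one | CC(C)[C@H]1COC(=O)N1C(=O)[C@@H](Oc1c(OC)cc(CC=C)cc1OC)[C@H](O[Si](C)(C)C(C)(C)C)c1cc(OC)c(OC)c(OC)c1
F9 | step 14 | (2R,3R)-2-(4-allyl-2,6-dimethoxyphenoxy)-3-(tert-butyldimethylsilyloxy)-3-(3,4,5-trimethoxyphenyl)propan-1-ol | C=CCc1cc(OC)c(O[C@H](CO)[C@H](O[Si](C)(C)C(C)(C)C)c2cc(OC)c(OC)c(OC)c2)c(OC)c1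
F10 | step 14 | (2R,3R)-2-(4-allyl-2,6-dimethoxyphenoxy)-3-(tert-butyldimethylsilyloxy)-3-(3,4,5-trimethoxyphenyl)propyl acetate | C=CCc1cc(OC)c(O[C@H](COC(C)=O)[C@H](O[Si](C)(C)C(C)(C)C)c2cc(OC)c(OC)c(OC)c2)c(OC)c1
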